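(The readings are simulated for substances that don't exist; scatter was added.)

The target is where we start. It is made by attack of nucleophile on electrophile and used by electrophile on target, so the electrophile cancels from the comparison of the two rates. Made over used is s[nucleophile]/[target], with s the rate constant of attack over that of the loss of target, so the ratio falls as [target] climbs, and where it stands at one, [target] equals s[nucleophile].

| flask | electrophile | nucleophile | protic impurity | remark | time |
|---|---|---|---|---|---|
| dusk | 0.80 M | 0.98 M | 0.016 M | run made earlier |  |
| summer | 0.80 M | 1.3 M | 0.016 M | run made earlier |  |
| midnight | 0.80 M | 1.7 M | 0.016 M | run made earlier |  |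
| north-west | 0.80 M | 0.880 M | 0.0160 M |  | 25 h |
| east | 0.80 M | 1.80 M | 0.0160 M |  | 25 h |

| run | time / h | electrophile / % | target / % |
|---|---|---|---|
| dusk | 4.00 | 79 | 6 |
| dusk | 8.00 | 63 | 15 |
| dusk | 10.0 | 56 | 13 |
| dusk | 15.0 | 41 | 14 |
| dusk | 20.0 | 35 | 7 |
| summer | 4.00 | 77 | 14 |
| summer | 8.00 | 49 | 18 |
| summer | 10.0 | 42 | 16 |
| summer | 15.0 | 32 | 18 |
| summer | 20.0 | 23 | 16 |
| midnight | 1.50 | 88 | 10 |
| midnight | 4.00 | 63 | 19 |
| midnight | 8.00 | 42 | 19 |
| midnight | 12.0 | 27 | 23 |
| midnight | 20.0 | 15 | 21 |

(standard deviation of a reading: 2 percentage points)

- a species is counted by the electrophile in it: one side product counts as two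
- the numbers in the tables scatter by 2 percentage points (one standard deviation)
- candidate steps: nucleophile + protic impurity -> quenched reagent; electrophile + nucleophile -> acid set free + target; electrophile + target -> side product; nucleophile + acid set free <-> protonated nucleophile

- part of the electrophile that has reacted at the end, north-west
- part of the electrophile that has reacted at the end, east
- what raising the concentration of nucleophile from its lowest to its highest value here does to the part of the electrophile that has reacted (changes below 5 percentage points count as none) (it falls / it rises / no change)

We take the protic impurity to quench its own amount of nucleophile and each attack to tie up a second nucleophile through the acid set free, so our balance puts free nucleophile in the midnight run at 1.07 M after 8.00 h and 0.836 M after 20.0 h. The last target reading of the midnight run, 21%, taken as a plateau where made over used is one, then gives the selectivity factor s, read as target over free nucleophile, of 0.201.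

On the plateau the balance becomes [nucleophile] = (a + [electrophile])/(1 + s), where a is the nucleophile charged beyond electrophile and protic impurity: 0.0640 M in north-west, 0.984 M in east. The fall of ln[electrophile] per hour between those midnight readings, divided by the mean free nucleophile, gives a loss constant g of 0.0901 L mol⁻¹ h⁻¹. Integrating to 25 h, we reach 63.3% reacted in north-west and 90.6% in east.

The weak link is g, taken from two scattered readings of one run. The dusk run, between 10.0 h and 20.0 h, gives 0.105 L mol⁻¹ h⁻¹, and the mean of the two moves us to 65.2% in north-west and 92.0% in east, which we commit to.

The forecast says 65% for north-west and 92% for east, and of the part reacted, as nucleophile is raised from its lowest to its highest value here, it says “it rises”: “More nucleophile raises the conversion because the reagent is no longer starved.”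

North-west gives 68.4% and east 93.3%, and of the part reacted, over that same rise in nucleophile, the answer is “it rises”, by 25 percentage points. In east, made over used falls from 1.55 at 4.33 h to 0.882 at 25.0 h. Our s, times the 48% of east's nucleophile still free at that end, gives target at 21.7% of the electrophile charged, and east holds 21.9%.

    nucleophile + protic impurity → quenched reagent (k = 4.60 × 10⁻⁴ L mol⁻¹ s⁻¹)
    electrophile + nucleophile → acid set free + target (k = 1.50 × 10⁻⁵ L mol⁻¹ s⁻¹)
    electrophile + target → side product (k = 8.40 × 10⁻⁵ L mol⁻¹ s⁻¹)
    nucleophile + acid set free ⇌ protonated nucleophile, settled at all times (K = 310 L mol⁻¹)

We put s to use on a neighbour of east charged with 0.20 M of electrophile. Even with two nucleophiles gone per electrophile charged, s[nucleophile] there is 0.278 M, more than the electrophile charged, so in that flask we expect [target] to stay under s[nucleophile], with no plateau of the kind read above. That flask gives 93.8% reacted, and its target, at 58.9%, holds more of the electrophile than its side product, at 34.9%.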